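**Plan**

- Retrosynthesis (isocoumarin numbering C1–C8a; ring B counted from the ether carbon C1' to the pentyl carbon C6'): the three phenols and the ring B acid are masked as methyl ethers and a tert-butyl ester. Ring C is then opened at O2–C3 and C4–C4a, which leads back to a C4a triflate and 1-heptyne. Last, O–C8 and C8a–C1 are cut together.
- Enabling feature: on ring A the ether oxygen sits on C8 and the carboxyl carbon C1 on the adjacent C8a, and the next carbon, C4a, carries an oxygen. C8/C8a can therefore be the two ends of an aryne polarised by that C4a oxygen, which afterwards becomes the triflate that brings in C4 and C3.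
- Forward: the ring B phenol is made from olivetol dimethyl ether through a symmetric dibromide, and the ring A silylaryl triflate from 3,5-bis(benzyloxy)phenol by directed metalation. The two are joined with CO2 in one flask, so rings A and B arrive preformed and ring C closes last by 6-endo lactonisation.
- Protecting groups: the C6 oxygen travels as a second benzyl ether, so the aryne precursor comes from a symmetric phenol with only one kind of ortho position. After hydrogenolysis the free C6 hydroxyl is methylated selectively and the chelated C4a hydroxyl is triflated.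
- The target has no stereocentre, so no stereocontrol is needed.

Key step: step 7

Remark: olivetol dimethyl ether 1 is taken as the purchased form of olivetol; otherwise one O-methylation (Me2SO4, K2CO3) precedes step 1.

**Route**

Step 1
Reactants: 1 1,3-dimethoxy-5-pentylbenzene
Product: 2 2,4-dibromo-1,5-dimethoxy-3-pentylbenzene
Conditions: NBS (2.1 equiv), MeCN, 0 °C to rt
Reagents that add atoms: N-bromosuccinimide, O=C1CCC(=O)N1Br
Why: Twofold electrophilic aromatic bromination should place each bromine para to one methoxy group and ortho to the other, that is at the two equivalent positions flanking the pentyl chain, because the position between the two methoxy groups is the least reactive towards NBS.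

Step 2
Reactants: 2 2,4-dibromo-1,5-dimethoxy-3-pentylbenzene
Product: 4 tert-butyl 3-bromo-4,6-dimethoxy-2-pentylbenzoate, via the aryllithium 3 (not isolated)
Conditions: n-BuLi (1.0 equiv), THF, −78 °C; then Boc2O, −78 °C to rt
Reagents that add atoms: di-tert-butyl dicarbonate, CC(C)(C)OC(=O)OC(=O)OC(C)(C)C; n-butyllithium, [Li]CCCC (lithium of intermediate 3 only)
Why: Bromine–lithium exchange with one equivalent of n-BuLi should stop after one bromine (the symmetry of 2 makes the choice irrelevant), and acylation of the aryllithium by Boc2O gives the tert-butyl ester directly.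

Step 3
Reactants: 4 tert-butyl 3-bromo-4,6-dimethoxy-2-pentylbenzoate
Product: 7 tert-butyl 3-hydroxy-4,6-dimethoxy-2-pentylbenzoate, via the aryllithium 5 (not isolated), via the lithium aryltrimethoxyborate 6 (not isolated)
Conditions: n-BuLi (1.05 equiv), THF, −78 °C; B(OMe)3, −78 to 0 °C; then AcOH, 30% H2O2, 0 °C to rt
Reagents that add atoms: hydrogen peroxide, OO; trimethyl borate, COB(OC)OC (atoms of intermediate 6 only); n-butyllithium, [Li]CCCC (lithium of intermediates 5 and 6 only)
Why: A second bromine–lithium exchange (the doubly ortho-substituted tert-butyl ester should be inert to n-BuLi at −78 °C), borylation and oxidative aryl migration from boron to oxygen (boronate oxidation) replace bromine by hydroxyl at the carbon between pentyl and methoxy.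

Step 4
Reactants: 8 3,5-bis(benzyloxy)phenol
Product: 9 3,5-bis(benzyloxy)phenyl N-isopropylcarbamate
Conditions: i-PrNCO, Et3N (cat.), CH2Cl2, rt
Reagents that add atoms: isopropyl isocyanate, CC(C)N=C=O
Why: Base-catalysed addition of the phenol to the isocyanate (carbamoylation) installs a directing group that can later be removed under mild conditions.

Step 5
Reactants: 9 3,5-bis(benzyloxy)phenyl N-isopropylcarbamate
Product: 13 3,5-bis(benzyloxy)-2-(trimethylsilyl)phenyl N-isopropylcarbamate, via the N-silyl carbamate 10 (not isolated), via its ortho-lithio derivative 11 (not isolated), via the N,C-disilyl carbamate 12 (not isolated)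
Conditions: TBSOTf, TMEDA, Et2O, 0 °C to rt; n-BuLi, TMEDA, −78 °C; TMSCl, −78 °C to rt; aq NaHSO4
Reagents that add atoms: chlorotrimethylsilane, C[Si](C)(C)Cl; tert-butyldimethylsilyl triflate, CC(C)(C)[Si](C)(C)OS(=O)(=O)C(F)(F)F (atoms of intermediates 10 to 12 only); n-butyllithium, [Li]CCCC (lithium of intermediate 11 only)
Why: Directed ortho-metalation should occur between the transiently N-silylated carbamate and the neighbouring benzyloxy group, a position that is the same on either side because 9 is symmetric, and TMSCl then silylates the aryllithium while the N–Si bond is hydrolysed on work-up.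

Step 6
Reactants: 13 3,5-bis(benzyloxy)-2-(trimethylsilyl)phenyl N-isopropylcarbamate
Product: 15 3,5-bis(benzyloxy)-2-(trimethylsilyl)phenyl trifluoromethanesulfonate, via the silylphenol 14 (not isolated)
Conditions: DBU, Et2NH, MeCN, 40 °C; then PhNTf2, rt
Reagents that add atoms: N-phenylbis(trifluoromethanesulfonimide), O=S(=O)(N(c1ccccc1)S(=O)(=O)C(F)(F)F)C(F)(F)F
Why: E1cB cleavage of the N-monosubstituted carbamate by DBU, with diethylamine scavenging the isocyanate, frees the phenoxide, which is O-triflated in the same flask by PhNTf2.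

Step 7
Reactants: 7 tert-butyl 3-hydroxy-4,6-dimethoxy-2-pentylbenzoate; 15 3,5-bis(benzyloxy)-2-(trimethylsilyl)phenyl trifluoromethanesulfonate; 16 carbon dioxide
Product: 19 2,4-bis(benzyloxy)-6-[3-(tert-butoxycarbonyl)-4,6-dimethoxy-2-pentylphenoxy]benzoic acid, via the cesium phenoxide 17 (not isolated), via the aryne 18 (not isolated)
Conditions: 7, CsOH·H2O (1.0 equiv), MeOH, rt, evaporation and azeotropic drying with PhMe; then 15 (1.5 equiv, slow addition), CsF (3 equiv), 18-crown-6, CO2 (1 atm), THF, 0 °C to rt; aq HCl to pH 3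
Reagents that add atoms: cesium hydroxide monohydrate, [Cs+].[OH-].O (cesium of intermediate 17 only)
Why: Proposed new method: fluoride attack on silicon in 15 expels triflate and releases aryne 18, the phenoxide 17 adds through oxygen to C8, and the aryl anion left on C8a, flanked only by the benzyloxy group and the new aryloxy group and so without a leaving group to expel, is captured by CO2 to form C8a–C1. The closest known reaction types are the three-component coupling of arynes with amines and CO2 to give anthranilic acids and the O-arylation of phenols by silylaryl triflates; what has not been shown is an oxygen nucleophile as encumbered as 17 in the carboxylative variant. No ring is closed and no stereocentre is created. The regioselectivity that the step needs should come from the benzyloxy group on C4a, whose inductive pull distorts the triple bond so that C8 is the electrophilic carbon and the charge develops on C8a ortho to oxygen. O- rather than C-arylation is secured because both ortho positions and the para position of the ring B phenoxide are substituted, and carboxylation rather than protonation is favoured by the proton-free medium (pre-dried cesium salt, THF, CO2 atmosphere, slow addition of 15).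

Step 8
Reactants: 19 2,4-bis(benzyloxy)-6-[3-(tert-butoxycarbonyl)-4,6-dimethoxy-2-pentylphenoxy]benzoic acid
Product: 20 methyl 2,4-bis(benzyloxy)-6-[3-(tert-butoxycarbonyl)-4,6-dimethoxy-2-pentylphenoxy]benzoate
Conditions: MeI, K2CO3, DMF, rt
Reagents that add atoms: iodomethane, CI
Why: SN2 O-alkylation of the carboxylate, which is insensitive to the two ortho substituents, protects the acid before the phenols are unmasked.

Step 9
Reactants: 20 methyl 2,4-bis(benzyloxy)-6-[3-(tert-butoxycarbonyl)-4,6-dimethoxy-2-pentylphenoxy]benzoate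
Product: 21 methyl 2-[3-(tert-butoxycarbonyl)-4,6-dimethoxy-2-pentylphenoxy]-4,6-dihydroxybenzoate
Conditions: H2 (1 atm), 10% Pd/C, EtOAc/MeOH, rt
Reagents that add atoms: none
Why: Catalytic hydrogenolysis should cleave both benzyl ethers and leave the methyl ethers, both esters and the diaryl ether untouched.

Step 10
Reactants: 21 methyl 2-[3-(tert-butoxycarbonyl)-4,6-dimethoxy-2-pentylphenoxy]-4,6-dihydroxybenzoate
Product: 22 methyl 2-[3-(tert-butoxycarbonyl)-4,6-dimethoxy-2-pentylphenoxy]-6-hydroxy-4-methoxybenzoate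
Conditions: MeI (1.05 equiv), K2CO3, acetone, rt
Reagents that add atoms: iodomethane, CI
Why: Selective Williamson O-methylation is expected at the C6 hydroxyl, which is para to the ester, more acidic and free, whereas the C4a hydroxyl is held in a hydrogen bond to the ester carbonyl and should not react with one equivalent of MeI at room temperature.

Step 11
Reactants: 22 methyl 2-[3-(tert-butoxycarbonyl)-4,6-dimethoxy-2-pentylphenoxy]-6-hydroxy-4-methoxybenzoate
Product: 23 methyl 2-[3-(tert-butoxycarbonyl)-4,6-dimethoxy-2-pentylphenoxy]-4-methoxy-6-[(trifluoromethanesulfonyl)oxy]benzoate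
Conditions: Tf2O, pyridine, CH2Cl2, 0 °C to rt
Reagents that add atoms: trifluoromethanesulfonic anhydride, O=S(=O)(OS(=O)(=O)C(F)(F)F)C(F)(F)F
Why: O-Sulfonylation of the remaining chelated phenol turns the C4a oxygen into a leaving group for cross-coupling.

Step 12
Reactants: 23 methyl 2-[3-(tert-butoxycarbonyl)-4,6-dimethoxy-2-pentylphenoxy]-4-methoxy-6-[(trifluoromethanesulfonyl)oxy]benzoate; 24 1-heptyne
Product: 25 methyl 2-[3-(tert-butoxycarbonyl)-4,6-dimethoxy-2-pentylphenoxy]-6-(hept-1-yn-1-yl)-4-methoxybenzoate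
Conditions: Pd(PPh3)2Cl2 (5 mol%), CuI (10 mol%), Et3N, DMF, 70 °C
Reagents that add atoms: none
Why: Sonogashira coupling, in which the triflate activated by the ortho ester adds oxidatively to zerovalent palladium and the copper acetylide transmetalates, forms the C4a–C4 bond.

Step 13
Reactants: 25 methyl 2-[3-(tert-butoxycarbonyl)-4,6-dimethoxy-2-pentylphenoxy]-6-(hept-1-yn-1-yl)-4-methoxybenzoate
Product: 26 4,6-dimethoxy-3-[(6-methoxy-1-oxo-3-pentyl-1H-isochromen-8-yl)oxy]-2-pentylbenzoic acid
Conditions: Cu(OTf)2 (10 mol%), TFA/CH2Cl2 (1:3), rt to 40 °C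
Reagents that add atoms: none
Why: Acid-promoted 6-endo-dig oxacyclisation, in which the ester carbonyl oxygen attacks the pentyl-bearing alkyne carbon activated by Cu(OTf)2 and TFA and the resulting 1-methoxy-2-benzopyrylium ion loses its methyl group to trifluoroacetate, should close ring C while the same medium cleaves the tert-butyl ester of ring B.

Step 14
Reactants: 26 4,6-dimethoxy-3-[(6-methoxy-1-oxo-3-pentyl-1H-isochromen-8-yl)oxy]-2-pentylbenzoic acid
Product: 27 4,6-dihydroxy-3-[(6-hydroxy-1-oxo-3-pentyl-1H-isochromen-8-yl)oxy]-2-pentylbenzoic acid (CNP0439913.0)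
Conditions: BBr3 (8 equiv), CH2Cl2, −78 °C to rt; ice-water
Reagents that add atoms: none
Why: Lewis-acid ether cleavage by BBr3 should remove the three aryl methyl ethers while the diaryl ether, the lactone and the carboxylic acid stay intact, and a cold aqueous quench guards the liberated 2,4-dihydroxybenzoic acid against decarboxylation.

**Compound list**

1 | 1,3-dimethoxy-5-pentylbenzene (olivetol dimethyl ether) | CCCCCc1cc(OC)cc(OC)c1 | starting material
2 | 2,4-dibromo-1,5-dimethoxy-3-pentylbenzene | CCCCCc1c(Br)c(OC)cc(OC)c1Br | intermediate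
3 | (3-bromo-4,6-dimethoxy-2-pentylphenyl)lithium | [Li]c1c(CCCCC)c(Br)c(OC)cc1OC | intermediate (not isolated)
4 | tert-butyl 3-bromo-4,6-dimethoxy-2-pentylbenzoate | CCCCCc1c(Br)c(OC)cc(OC)c1C(=O)OC(C)(C)C | intermediate
5 | [3-(tert-butoxycarbonyl)-4,6-dimethoxy-2-pentylphenyl]lithium | [Li]c1c(CCCCC)c(C(=O)OC(C)(C)C)c(OC)cc1OC | intermediate (not isolated)
6 | lithium [3-(tert-butoxycarbonyl)-4,6-dimethoxy-2-pentylphenyl]trimethoxyborate | [Li+].CCCCCc1c([B-](OC)(OC)OC)c(OC)cc(OC)c1C(=O)OC(C)(C)C | intermediate (not isolated)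
7 | tert-butyl 3-hydroxy-4,6-dimethoxy-2-pentylbenzoate (ring B phenol) | CCCCCc1c(O)c(OC)cc(OC)c1C(=O)OC(C)(C)C | intermediate
8 | 3,5-bis(benzyloxy)phenol | Oc1cc(OCc2ccccc2)cc(OCc2ccccc2)c1 | starting material
9 | 3,5-bis(benzyloxy)phenyl N-isopropylcarbamate | CC(C)NC(=O)Oc1cc(OCc2ccccc2)cc(OCc2ccccc2)c1 | intermediate
10 | 3,5-bis(benzyloxy)phenyl N-(tert-butyldimethylsilyl)-N-isopropylcarbamate | CC(C)N([Si](C)(C)C(C)(C)C)C(=O)Oc1cc(OCc2ccccc2)cc(OCc2ccccc2)c1 | intermediate (not isolated)
11 | [2,4-bis(benzyloxy)-6-({[tert-butyldimethylsilyl](isopropyl)carbamoyl}oxy)phenyl]lithium | CC(C)N([Si](C)(C)C(C)(C)C)C(=O)Oc1cc(OCc2ccccc2)cc(OCc2ccccc2)c1[Li] | intermediate (not isolated)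
12 | 3,5-bis(benzyloxy)-2-(trimethylsilyl)phenyl N-(tert-butyldimethylsilyl)-N-isopropylcarbamate | CC(C)N([Si](C)(C)C(C)(C)C)C(=O)Oc1cc(OCc2ccccc2)cc(OCc2ccccc2)c1[Si](C)(C)C | intermediate (not isolated)
13 | 3,5-bis(benzyloxy)-2-(trimethylsilyl)phenyl N-isopropylcarbamate | CC(C)NC(=O)Oc1cc(OCc2ccccc2)cc(OCc2ccccc2)c1[Si](C)(C)C | intermediate
14 | 3,5-bis(benzyloxy)-2-(trimethylsilyl)phenol | Oc1cc(OCc2ccccc2)cc(OCc2ccccc2)c1[Si](C)(C)C | intermediate (not isolated)
15 | 3,5-bis(benzyloxy)-2-(trimethylsilyl)phenyl trifluoromethanesulfonate (aryne precursor) | C[Si](C)(C)c1c(OCc2ccccc2)cc(OCc2ccccc2)cc1OS(=O)(=O)C(F)(F)F | intermediate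
16 | carbon dioxide | O=C=O | starting material
17 | cesium 3-(tert-butoxycarbonyl)-4,6-dimethoxy-2-pentylphenoxide | [Cs+].CCCCCc1c([O-])c(OC)cc(OC)c1C(=O)OC(C)(C)C | intermediate (not isolated)
18 | 3,5-bis(benzyloxy)benzyne (3,5-bis(benzyloxy)-1,2-didehydrobenzene) | C1#CC(OCc2ccccc2)=CC(OCc2ccccc2)=C1 | intermediate (not isolated)
19 | 2,4-bis(benzyloxy)-6-[3-(tert-butoxycarbonyl)-4,6-dimethoxy-2-pentylphenoxy]benzoic acid | CCCCCc1c(Oc2cc(OCc3ccccc3)cc(OCc3ccccc3)c2C(=O)O)c(OC)cc(OC)c1C(=O)OC(C)(C)C | intermediate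
20 | methyl 2,4-bis(benzyloxy)-6-[3-(tert-butoxycarbonyl)-4,6-dimethoxy-2-pentylphenoxy]benzoate | CCCCCc1c(Oc2cc(OCc3ccccc3)cc(OCc3ccccc3)c2C(=O)OC)c(OC)cc(OC)c1C(=O)OC(C)(C)C | intermediate
21 | methyl 2-[3-(tert-butoxycarbonyl)-4,6-dimethoxy-2-pentylphenoxy]-4,6-dihydroxybenzoate | CCCCCc1c(Oc2cc(O)cc(O)c2C(=O)OC)c(OC)cc(OC)c1C(=O)OC(C)(C)C | intermediate
22 | methyl 2-[3-(tert-butoxycarbonyl)-4,6-dimethoxy-2-pentylphenoxy]-6-hydroxy-4-methoxybenzoate | CCCCCc1c(Oc2cc(OC)cc(O)c2C(=O)OC)c(OC)cc(OC)c1C(=O)OC(C)(C)C | intermediate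
23 | methyl 2-[3-(tert-butoxycarbonyl)-4,6-dimethoxy-2-pentylphenoxy]-4-methoxy-6-[(trifluoromethanesulfonyl)oxy]benzoate | CCCCCc1c(Oc2cc(OC)cc(OS(=O)(=O)C(F)(F)F)c2C(=O)OC)c(OC)cc(OC)c1C(=O)OC(C)(C)C | intermediate
24 | 1-heptyne | CCCCCC#C | starting material
25 | methyl 2-[3-(tert-butoxycarbonyl)-4,6-dimethoxy-2-pentylphenoxy]-6-(hept-1-yn-1-yl)-4-methoxybenzoate | CCCCCC#Cc1cc(OC)cc(Oc2c(OC)cc(OC)c(C(=O)OC(C)(C)C)c2CCCCC)c1C(=O)OC | intermediate
26 | 4,6-dimethoxy-3-[(6-methoxy-1-oxo-3-pentyl-1H-isochromen-8-yl)oxy]-2-pentylbenzoic acid | CCCCCc1cc2cc(OC)cc(Oc3c(OC)cc(OC)c(C(=O)O)c3CCCCC)c2c(=O)o1 | intermediate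
27 | 4,6-dihydroxy-3-[(6-hydroxy-1-oxo-3-pentyl-1H-isochromen-8-yl)oxy]-2-pentylbenzoic acid (CNP0439913.0) | CCCCCc1cc2cc(O)cc(Oc3c(O)cc(O)c(C(=O)O)c3CCCCC)c2c(=O)o1 | target

**Summary**

Total step count: 14.
Longest linear sequence: 11 steps (steps 1, 2, 3, 7 to 14; the branch through steps 4, 5, 6 is equally long).

Steps most likely to fail:

1. Step 7 (proposed new method). The aryl anion may be protonated before it meets CO2, which would give the diaryl ether without the carboxyl group. The phenoxide may also be held back as its aryl carbonate, so that the aryne oligomerises or inserts into the carbonate. Fallback by known chemistry, setting out from 7: purchased methyl 2,4,6-trihydroxybenzoate F1 is benzylated at its two more acidic hydroxyls (BnBr 2 equiv, K2CO3, acetone) to methyl 2,4-bis(benzyloxy)-6-hydroxybenzoate F2. The remaining chelated phenol is converted with Tf2O and pyridine into methyl 2,4-bis(benzyloxy)-6-[(trifluoromethanesulfonyl)oxy]benzoate F3. F3 is then joined to phenol 7 by palladium-catalysed C–O cross-coupling (Pd(OAc)2, t-BuXPhos, K3PO4, toluene, 100 °C), which should give ester 20 directly; the route resumes at 20.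

2. Step 13. Closure may go 5-exo to an alkylidene phthalide, the alkyne may be hydrated to an aryl ketone, or the tert-butyl cation may alkylate the electron-rich rings. Fallback, setting out from 25: iodine with NaHCO3 in MeCN effects electrophilic 6-endo iodolactonisation, with loss of the ester methyl group, to tert-butyl 3-[(4-iodo-6-methoxy-1-oxo-3-pentyl-1H-isochromen-8-yl)oxy]-4,6-dimethoxy-2-pentylbenzoate F4. Palladium-catalysed transfer hydrogenolysis (Pd(OAc)2, PPh3, HCO2H, Et3N, DMF) removes the iodine to give tert-butyl 4,6-dimethoxy-3-[(6-methoxy-1-oxo-3-pentyl-1H-isochromen-8-yl)oxy]-2-pentylbenzoate F5. TFA in CH2Cl2 at room temperature then cleaves the tert-butyl ester and returns to the route at 26.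

3. Step 5. n-BuLi may deprotonate a benzylic position of the benzyl ethers, or the carbamoyl group may migrate to carbon (anionic Fries rearrangement) before silylation. Fallback, setting out from 8: NBS in CH2Cl2 at −78 °C brominates ortho to the hydroxyl to give 3,5-bis(benzyloxy)-2-bromophenol F6, to be separated from any para isomer. Hexamethyldisilazane converts it into [3,5-bis(benzyloxy)-2-bromophenoxy]trimethylsilane F7. n-BuLi in THF at −100 °C triggers bromine–lithium exchange and 1,3 O-to-C silyl migration (retro-Brook rearrangement) to lithium 3,5-bis(benzyloxy)-2-(trimethylsilyl)phenoxide F8, which is triflated in the same flask with Tf2O; the route resumes at 15.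

**Further compounds**

F1 | step 7 | methyl 2,4,6-trihydroxybenzoate (purchased building block) | COC(=O)c1c(O)cc(O)cc1O
F2 | step 7 | methyl 2,4-bis(benzyloxy)-6-hydroxybenzoate | COC(=O)c1c(O)cc(OCc2ccccc2)cc1OCc1ccccc1
F3 | step 7 | methyl 2,4-bis(benzyloxy)-6-[(trifluoromethanesulfonyl)oxy]benzoate | COC(=O)c1c(OS(=O)(=O)C(F)(F)F)cc(OCc2ccccc2)cc1OCc1ccccc1
F4 | step 13 | tert-butyl 3-[(4-iodo-6-methoxy-1-oxo-3-pentyl-1H-isochromen-8-yl)oxy]-4,6-dimethoxy-2-pentylbenzoate | CCCCCc1oc(=O)c2c(Oc3c(OC)cc(OC)c(C(=O)OC(C)(C)C)c3CCCCC)cc(OC)cc2c1I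
F5 | step 13 | tert-butyl 4,6-dimethoxy-3-[(6-methoxy-1-oxo-3-pentyl-1H-isochromen-8-yl)oxy]-2-pentylbenzoate | CCCCCc1cc2cc(OC)cc(Oc3c(OC)cc(OC)c(C(=O)OC(C)(C)C)c3CCCCC)c2c(=O)o1
F6 | step 5 | 3,5-bis(benzyloxy)-2-bromophenol | Oc1cc(OCc2ccccc2)cc(OCc2ccccc2)c1Br
F7 | step 5 | [3,5-bis(benzyloxy)-2-bromophenoxy]trimethylsilane | C[Si](C)(C)Oc1cc(OCc2ccccc2)cc(OCc2ccccc2)c1Br
F8 | step 5 | lithium 3,5-bis(benzyloxy)-2-(trimethylsilyl)phenoxide | [Li+].[O-]c1cc(OCc2ccccc2)cc(OCc2ccccc2)c1[Si](C)(C)C
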